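The data were generated by integration with constants of no real substance, and the scatter is random.

I decide to count turnovers before I choose a remedy for Saturday's flask, the one asked about, and I begin from what stands on the bench.

common to all: electrophile 0.74 M; gas 73 mM (held)

| run | nucleophile | temperature | remark | time |
|---|---|---|---|---|
| Saturday's | 0.74 M | 25 °C | the very flask that is asked about, followed so far |  |
| Sunday's | 0.74 M | 31 °C | run made earlier |  |
| flask | 0.740 M | 25 °C |  | 20 h |

- Saturday's (time / h: target / %, electrophile / %): 5.00: 74, 11; 10.0: 66, 6; 15.0: 58, 3; 20.0: 55, 3
- Sunday's (time / h: target / %, electrophile / %): 5.00: 67, 5; 10.0: 66, 0; 15.0: 62, 0; 20.0: 64, 3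

(readings scatter by 2 percentage points)

- target that was removed still counts
- at the start none of the gas is in solution
- additions bring no volume worth counting

- noon: change nothing and wait 10 h more
- autumn: at 20 h add nucleophile, 100% of the amount charged, then wait 10 h
- midnight: at 20 h take out 90% of the target then present, then wait 10 h
- summer: at 20 h raise the temperature by 25 K, then wait 10 h

1. target, in percent of the electrophile first charged, at 20 h
2. the remedy with the largest gain of target, or "none" below 2 percentage points (noon / autumn / midnight / summer / none)
3. target present, with what was taken out counted in, in percent of the electrophile first charged, after autumn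
4. target present, with what was taken out counted in, in percent of the electrophile first charged, after summer

For second-order coupling at equal charges, I fold rate constant, charge and time into one number, D = k·c_electrophile·t, and the share of electrophile left is then one over one plus D. Saturday's reading of 11% at 5.00 h, with its scatter of 2 percentage points, gives for 20 h a count of 32.4 turnovers offered to each electrophile. So 3.00% should remain and 97.0% should have coupled, and Saturday's last reading of 3% stands beside that. But one number is not enough, since target reads 55%, which is 42 points short of the coupled share, and it has been falling after the coupling slowed.

I therefore take 55% for now. Autumn offers the remaining electrophile 16.2 pseudo-first-order turnovers in 10 h, so it can add about 3 points, while Saturday's target fell 3 points over the last 5.00 h; I expect no useful gain. Sunday's warmer flask reads 64% at 20.0 h, higher than Saturday's, so I choose summer.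

The forecast says 55% (52% to 58%), summer as best, 56% after autumn and 84% after summer (70% to 93%), on the ground that “A lower plateau in the colder run points to a reversible, exothermic sink”.

    electrophile + nucleophile → acid set free + target (k = 0.0570 M⁻¹ min⁻¹, Ea = 61.0 kJ mol⁻¹)
    nucleophile + acid set free ⇌ protonated nucleophile, settled at all times (K = 120 M⁻¹, ΔH = −44.0 kJ mol⁻¹)
    acid set free + free base ⇌ salt of the base, settled at all times (K = 4200 M⁻¹, ΔH = −13.0 kJ mol⁻¹)
    gas ⇌ free base, rate k4*(csat - [free base]) (kL = 0.160 min⁻¹)
    target ⇌ isomer of the product (K = 0.960, k = 0.00100 min⁻¹, Ea = 91.0 kJ mol⁻¹, ΔH = −69.0 kJ mol⁻¹)
    (constants at 25 °C)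

The flask gives 55.1%, and summer wins, gaining 34 points to reach 89.5%, while autumn ends at 52.9%. With the turning of target into isomer of the product struck out, this flask stands at 97.5% at 20 h, beside the coupled share of 97.0% from D. The neighbour with 1.9 M of electrophile offers its nucleophile, the limiting reagent, 50.7 turnovers against the electrophile's excess, and that flask's nucleophile stands at 0% at 20.0 h; its charges leave 61.1% of the electrophile uncoupled, and that flask holds 61.1%.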